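## Structural features

The target is an achiral 4H-chromen-4-one (benzo ring A fused to pyranone ring C; O1, C2–C4, C4a, C5–C8, C8a) with a heptyl chain at C5 and a hydroxyl at C7. Its C2 is joined through one methylene (C9) to C2' of a pentasubstituted benzoic acid, ring B, in which C1' carries CO2H, C3', C4' and C6' carry OH, and C5' carries the only ring hydrogen. There is no stereocentre, so the whole problem is constitutional. Ring B is a hydroxyquinol: O3' and O6' are para to each other, O4' is ortho to O3', and the two carbon substituents sit side by side between O6' and O3'. Fragile points are the hydroxyquinol (oxidised by air to a hydroxyquinone, fastest in base), the electron-rich salicylic acid unit (decarboxylation in hot acid), the pyranone ring (opened by hydroxide), and the carboxyl group, which is placed to add to C2 and could carry the chromone acid toward an isocoumarin isomer under strong acid. The real difficulty is the bond C9–C2', which lies at the most hindered position of ring B between the carboxyl carbon and O3', together with the five-fold substitution of that ring. The key step exploits two features. The para pair O3'/O6' makes ring B the reduced form of a 1,4-benzoquinone in which C2' is β to the C6' carbonyl and to the C1' ester carbonyl. C9 is the vinylogous α-carbon of C4=O through C2=C3, so the two halves are by nature an acceptor and a donor.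

## Logic of the disconnections

11 to 10. The O–C(CH3)3 bond of the ester on C1' and the O–CH3 bond on O4' are cut. The acid stays masked and O4' stays alkylated until the end because both groups are needed in the acceptor of the key step. The demand is one reagent that removes both without opening ring C, and a work-up free of air and base.

10 to 5 and 8 (key disconnection, through 9). The bond C9–C2' is cut. In one sentence, the route is the conjugate addition of 5 to 8. The cut is made here because the hydroquinone pattern of ring B is the retron of an addition to a quinone. The gain is two fragments of similar size, each two or three steps from a catalogue arene, with the five-fold substitution of ring B arising from a tetrasubstituted arene without any metalation. The demands are reaction of 5 at its exocyclic carbon, reaction of 8 at the carbon between ester and ketone, and suppression of electron transfer between product and acceptor.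

5 to 4. The two O–Si bonds (O7 and O4) are cut and the C9–H is restored. This turns the inert methyl group of 4 into a neutral carbon nucleophile and protects O7 in the same operation. The demand is enolisation toward C9 and not toward the benzylic carbon of the heptyl chain.

4 to 2 (through 3). O1–C2 and C2–C3 are cut. This is the ordinary pyranone annulation, used here on a methylchromone where no second carbonyl or acidic benzylic position can interfere. The demand is tolerance of the free para hydroxyl.

2 to 1. The aryl–acyl bond is cut. The two positions of 1 ortho to the alkyl chain are equivalent by symmetry. The demand is attack para to a hydroxyl and not between the two hydroxyls.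

8 to 7 to 6. The two quinone C=O groups are traced back to a para pair of methoxy groups, and the ester O–C bond is then cut. The gain is a commercial arene that already holds every oxygen of ring B. The demand is oxidation that spares the third methoxy group and the ester.

## Other disconnections considered

Alternative 1: The first idea is to cut O1–C2 and C2–C3 and close ring C last at oxygen. A 4-O-protected form of 2 would be O-acylated with 2-[2-(methoxycarbonyl)-3,5,6-trimethoxyphenyl]acetic acid A1. A Baker–Venkataraman shift would give the 1,3-diketone methyl 2-[4-(2-heptyl-6-hydroxy-4-methoxyphenyl)-2,4-dioxobutyl]-3,4,6-trimethoxybenzoate A2, and acid would close the chromone. A1 is itself a pentasubstituted arene that needs a directed metalation, a two-carbon homologation and differentiation of two carboxyl groups. Its benzylic CH2 is doubly activated, so base should favour ketene formation from the aryl ester over acyl transfer. A2 can close on the C2 ketone either through the phenol (chromone) or through the ester oxygen (isocoumarin). The chosen plan never makes a homophthalate and builds ring C before ring B is present.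

Alternative 2: C9–C2' and C1'–CO2 are cut together. The aryne 3,4,6-trimethoxybenzyne A4, released by fluoride from 3,5,6-trimethoxy-2-(trimethylsilyl)phenyl trifluoromethanesulfonate A3, would insert into the C–C bond of a malonate diester to give methyl 3,4,6-trimethoxy-2-(2-methoxy-2-oxoethyl)benzoate A5. In a 3-alkoxyaryne the nucleophile adds at the aryne carbon remote from the oxygen. In A4 both aryne carbons have an ortho methoxy group (C6' and C3'), so this bias cancels. The C4' methoxy only buttresses its neighbour and would, if anything, steer the carbon nucleophile to C1', the wrong end. A3 also needs several steps, and A5 still requires the annulation of alternative 1.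

Alternative 3: Ring B is made from a furan by cutting C1'–C6' and C2'–C3'. tert-Butyl[(4-methoxyfuran-2-yl)oxy]dimethylsilane A6 would add to an allene-1,3-dicarboxylate diester in a Diels–Alder reaction. Opening of the oxygen bridge and shift of the exocyclic double bond would give methyl 6-[(tert-butyldimethylsilyl)oxy]-3-hydroxy-4-methoxy-2-(2-methoxy-2-oxoethyl)benzoate A7. The regiochemistry is matched, because the nucleophilic C5 of the furan meets the central allene carbon. The product is again only a homophthalate. Its free O3'–H next to CH2CO2Me invites lactonisation to a benzofuranone, and protection, ester differentiation and the base-sensitive acyl transfer remain. The chosen plan reaches the same ring B pattern from a commercial arene in two steps and forms C9–C2' directly.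

Key step: step 6

Assumption: 1 and 6 are catalogue compounds; the locants are those defined under "Structural features".

## Steps

Step 1
Reactants: 1 5-heptylbenzene-1,3-diol
Product: 2 1-(2-heptyl-4,6-dihydroxyphenyl)ethan-1-one
Conditions: AcOH, ZnCl2, 140 °C; aq. HCl work-up
Reagents that add atoms: acetic acid, CC(=O)O
Why: Nencki-type Friedel–Crafts acylation (O-acetylation and Fries shift under ZnCl2); attack should occur para to one hydroxyl and ortho to the other, as in the acylation of orcinol; the two such positions of 1 are equivalent by symmetry and the chelated o-hydroxy ketone is deactivated toward a second acylation.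

Step 2
Reactants: 2 1-(2-heptyl-4,6-dihydroxyphenyl)ethan-1-one
Product: 4 5-heptyl-7-hydroxy-2-methyl-4H-chromen-4-one, via 7-acetoxy-5-heptyl-2-methylchromone 3 (not isolated)
Conditions: Ac2O, NaOAc, 170 °C; then Na2CO3, H2O/MeOH, reflux; HCl to pH 3
Reagents that add atoms: acetic anhydride, CC(=O)OC(C)=O
Why: Kostanecki–Robinson reaction: O-acetylation, base-mediated acyl shift to the ketone methyl (Baker–Venkataraman type) and cyclodehydration should give 3; the carbonate stage hydrolyses the 7-acetate and reverses any further C-acetylation at C3 by retro-Claisen cleavage.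

Step 3
Reactants: 4 5-heptyl-7-hydroxy-2-methyl-4H-chromen-4-one
Product: 5 4,7-bis[(tert-butyldimethylsilyl)oxy]-5-heptyl-2-methylidene-2H-chromene
Conditions: TBSOTf (2.3 equiv), Et3N (3 equiv), CH2Cl2, 0 °C to rt; pentane, filtration under Ar; used crude
Reagents that add atoms: tert-butyldimethylsilyl trifluoromethanesulfonate, CC(C)(C)[Si](C)(C)OS(=O)(=O)C(F)(F)F
Why: Phenol silylation and soft enolisation: O-silylation of C4=O gives a 4-silyloxybenzopyrylium triflate whose 2-methyl group is acidic enough for Et3N, so the neutral methylidene chromene (a pyrylium anhydrobase and silyl dienol ether) should result; deprotonation at the benzylic CH2 of the heptyl chain would break benzenoid aromaticity and should not compete.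

Step 4
Reactants: 6 2,4,5-trimethoxybenzoic acid
Product: 7 tert-butyl 2,4,5-trimethoxybenzoate
Conditions: tert-butyl 2,2,2-trichloroacetimidate (2 equiv), CH2Cl2/cyclohexane, rt
Reagents that add atoms: tert-butyl 2,2,2-trichloroacetimidate, CC(C)(C)OC(=N)C(Cl)(Cl)Cl
Why: Esterification with an alkyl trichloroacetimidate: the acid protonates the imidate and the carboxylate captures the tert-butyl cation; no external acid is present, so the electron-rich ring should not be tert-butylated.

Step 5
Reactants: 7 tert-butyl 2,4,5-trimethoxybenzoate
Product: 8 tert-butyl 4-methoxy-3,6-dioxocyclohexa-1,4-diene-1-carboxylate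
Conditions: (NH4)2Ce(NO3)6 (2.5 equiv), MeCN/H2O, 0 °C, short reaction time; used at once
Reagents that add atoms: water, O
Why: Oxidative demethylation of a para-dimethoxyarene by tetravalent cerium: two one-electron oxidations, ipso attack of water at C2 and C5 and loss of methanol should give the para-quinone; the 4-methoxy group remains as a vinylogous ester and tempers the electrophilicity of the product.

Step 6
Reactants: 5 4,7-bis[(tert-butyldimethylsilyl)oxy]-5-heptyl-2-methylidene-2H-chromene; 8 tert-butyl 4-methoxy-3,6-dioxocyclohexa-1,4-diene-1-carboxylate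
Product: 10 tert-butyl 2-[(5-heptyl-7-hydroxy-4-oxo-4H-chromen-2-yl)methyl]-3,6-dihydroxy-4-methoxybenzoate, via bis-silyl Michael adduct 9 (not isolated)
Conditions: 8 (1.0 equiv) added slowly to 5 (1.2 equiv), CH2Cl2, −78 to −20 °C; then KHF2, MeOH, rt; aq. Na2S2O4 wash
Reagents that add atoms: none
Why: Vinylogous Mukaiyama–Michael addition: the exocyclic CH2 of 5 is both the δ-terminus of the silyl dienol ether and the β-carbon of the O1–C2 enol ether, and its attack on C2 of 8 turns the pyran into an aromatic 4-silyloxybenzopyrylium, which is why reaction should occur at CH2 and not at C3. C2 of 8 is β to the C6 ketone and to the ester carbonyl, whereas C5 is the electron-rich α-carbon of the vinylogous ester MeO–C4=C5–C6=O, so only C2 should accept the nucleophile, which places the new bond between the ester and O3'. Silyl transfer from the pyrylium oxygen to the quinone enolate oxygen restores the chromone, enolisation of the remaining ketone aromatises ring B to give 9, and KHF2 then cleaves both aryl silyl ethers. The closest known reaction type is the uncatalysed or silyl-triflate-catalysed conjugate addition of silyl enol ethers, silyl ketene acetals and 2-silyloxyfurans to 2-acyl- and 2-alkoxycarbonyl-1,4-benzoquinones. No ring is closed and no stereocentre is formed; a Diels–Alder reaction is excluded because the C4=C3–C2=CH2 diene of 5 is locked s-trans. The step needs conjugate addition to win over redox exchange and over a second addition: slow addition of 8 to an excess of 5 at low temperature keeps the acceptor concentration low, the product stays silylated until the quench, and the dithionite wash returns any oxidised product to the hydroquinone. Attack of O3' on C2 of the pyrylium would give a spiroketal, but this is the formal oxa-Michael adduct of a chromone and a phenol and should revert to the open chromone under the mildly acidic fluoride conditions.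

Step 7
Reactants: 10 tert-butyl 2-[(5-heptyl-7-hydroxy-4-oxo-4H-chromen-2-yl)methyl]-3,6-dihydroxy-4-methoxybenzoate
Product: 11 2-[(5-heptyl-7-hydroxy-4-oxo-4H-chromen-2-yl)methyl]-3,4,6-trihydroxybenzoic acid
Conditions: BBr3 (8 equiv), CH2Cl2, −78 to 0 °C; degassed aq. ascorbic acid work-up; reversed-phase chromatography (acidic eluent)
Reagents that add atoms: none
Why: Lewis-acid dealkylation: BBr3 ionises the tert-butyl ester and, after complexation of O4', bromide cleaves the O–CH3 bond with help from the neighbouring O3' borate; chromones and phenols tolerate the reagent, and a cold, oxygen-free, acidic work-up should protect the hydroxyquinol acid.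

## Compound list

1 | 5-heptylbenzene-1,3-diol | CCCCCCCc1cc(O)cc(O)c1 | starting material
2 | 1-(2-heptyl-4,6-dihydroxyphenyl)ethan-1-one | CCCCCCCc1cc(O)cc(O)c1C(C)=O | intermediate
3 | 5-heptyl-2-methyl-4-oxo-4H-chromen-7-yl acetate | CCCCCCCc1cc(OC(C)=O)cc2oc(C)cc(=O)c12 | intermediate
4 | 5-heptyl-7-hydroxy-2-methyl-4H-chromen-4-one | CCCCCCCc1cc(O)cc2oc(C)cc(=O)c12 | intermediate
5 | 4,7-bis[(tert-butyldimethylsilyl)oxy]-5-heptyl-2-methylidene-2H-chromene | CCCCCCCc1cc(O[Si](C)(C)C(C)(C)C)cc2OC(=C)C=C(O[Si](C)(C)C(C)(C)C)c12 | intermediate
6 | 2,4,5-trimethoxybenzoic acid | COc1cc(OC)c(C(=O)O)cc1OC | starting material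
7 | tert-butyl 2,4,5-trimethoxybenzoate | COc1cc(OC)c(C(=O)OC(C)(C)C)cc1OC | intermediate
8 | tert-butyl 4-methoxy-3,6-dioxocyclohexa-1,4-diene-1-carboxylate | COC1=CC(=O)C(C(=O)OC(C)(C)C)=CC1=O | intermediate
9 | tert-butyl 6-[(tert-butyldimethylsilyl)oxy]-2-({7-[(tert-butyldimethylsilyl)oxy]-5-heptyl-4-oxo-4H-chromen-2-yl}methyl)-3-hydroxy-4-methoxybenzoate (drawn as the O6'-silyl form; the silyl position does not matter because both groups are removed in the same flask) | CCCCCCCc1cc(O[Si](C)(C)C(C)(C)C)cc2oc(Cc3c(O)c(OC)cc(O[Si](C)(C)C(C)(C)C)c3C(=O)OC(C)(C)C)cc(=O)c12 | intermediate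
10 | tert-butyl 2-[(5-heptyl-7-hydroxy-4-oxo-4H-chromen-2-yl)methyl]-3,6-dihydroxy-4-methoxybenzoate | CCCCCCCc1cc(O)cc2oc(Cc3c(O)c(OC)cc(O)c3C(=O)OC(C)(C)C)cc(=O)c12 | intermediate
11 | 2-[(5-heptyl-7-hydroxy-4-oxo-4H-chromen-2-yl)methyl]-3,4,6-trihydroxybenzoic acid | CCCCCCCc1cc(O)cc2oc(Cc3c(O)c(O)cc(O)c3C(=O)O)cc(=O)c12 | target

## Step count and least certain steps

Total step count: 7. Longest linear sequence: 5 steps (steps 1, 2, 3, 6, 7); the second branch (steps 4, 5) joins at step 6.

Step 6 (key step). Electron transfer between the electron-rich donor or the product hydroquinone and unreacted acceptor may consume the quinone. Loss of a C9 proton at the pyrylium stage may regenerate a nucleophile and lead to a second addition. Adventitious acid may hydrolyse the dienol ether before the C–C bond forms. The fallback makes the same bond with reversed polarity; it sets out from 5 and 7 and returns at 11. Bromination of 5 at the exocyclic carbon with NBS (THF, −78 °C) gives 2-(bromomethyl)-7-[(tert-butyldimethylsilyl)oxy]-5-heptyl-4H-chromen-4-one F1. Metalation of 7 at C6, between the ester and the 5-methoxy group, with Mg(TMP)2·2LiCl (TMP = 2,2,6,6-tetramethylpiperidide) and transmetalation with ZnCl2 gives [2-(tert-butoxycarbonyl)-3,5,6-trimethoxyphenyl]zinc chloride F2. Negishi coupling of F1 with F2 (Pd(OAc)2 and SPhos, which form zerovalent palladium in the flask, THF) gives tert-butyl 2-({7-[(tert-butyldimethylsilyl)oxy]-5-heptyl-4-oxo-4H-chromen-2-yl}methyl)-3,4,6-trimethoxybenzoate F3. BBr3 then removes the three methyl groups, the tert-butyl group and the silyl group to give 11.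

Step 3. Deprotonation of the pyrylium triflate may stop at an equilibrium, the amine may add reversibly at C2, and the dienol ether may be hydrolysed during salt removal. The fallback replaces the silyl dienol ether by an ester-stabilised carbanion; it sets out from 4 and returns at 11. TBSCl and imidazole give 7-[(tert-butyldimethylsilyl)oxy]-5-heptyl-2-methyl-4H-chromen-4-one F4. Deprotonation at C9 with LiN(SiMe3)2 (2.2 equiv, THF, −78 °C) and C-acylation with Boc2O give tert-butyl 2-{7-[(tert-butyldimethylsilyl)oxy]-5-heptyl-4-oxo-4H-chromen-2-yl}acetate F5. F5 is a vinylogous malonate-type C–H acid, and with catalytic K2CO3 in MeCN it should add to C2 of 8 to give racemic tert-butyl 2-(2-tert-butoxy-1-{7-[(tert-butyldimethylsilyl)oxy]-5-heptyl-4-oxo-4H-chromen-2-yl}-2-oxoethyl)-3,6-dihydroxy-4-methoxybenzoate F6. BBr3 cleaves both tert-butyl esters, the methyl ether and the silyl ether. The chromon-2-ylacetic acid so formed is a vinylogous β-keto acid and should lose CO2 on gentle warming, which removes the stereocentre and gives 11.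

Step 7. The many Lewis-basic oxygens may sequester the reagent and stall ether cleavage. The tert-butyl cation may be recaptured by an electron-rich ring. The liberated carboxyl group may add to C2 and start a ring-chain isomerisation toward an isocoumarin. The product may decarboxylate or be oxidised by air during work-up. The fallback changes the protecting groups so that the last step is a neutral hydrogenolysis; it sets out from 6, uses 5, and returns at 11. BBr3 on 6 gives 2,4,5-trihydroxybenzoic acid F9. BnBr (2 equiv) and K2CO3 in DMF alkylate the carboxylate and the most acidic hydroxyl (para to the ester) to give benzyl 4-(benzyloxy)-2,5-dihydroxybenzoate F10. Ag2O oxidises the hydroquinone to benzyl 4-(benzyloxy)-3,6-dioxocyclohexa-1,4-diene-1-carboxylate F11. Addition of 5 under the conditions of step 6 gives benzyl 4-(benzyloxy)-2-[(5-heptyl-7-hydroxy-4-oxo-4H-chromen-2-yl)methyl]-3,6-dihydroxybenzoate F12. H2 over Pd/C in EtOAc removes both benzyl groups and gives 11.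

Step 5. The ester slows the first electron transfer, so oxidation may be incomplete. Loss of the adjacent 4,5-methoxy pair may give an ortho-quinone. Hydrolysis of the vinylogous ester or of the tert-butyl ester and decomposition of the quinone on silica are further risks. The fallback replaces arene oxidation by dearomatisation of a phenol; it sets out from 6 and returns at 8. BCl3 (CH2Cl2, 0 °C) removes only the methyl group ortho to the carboxyl group by chelation and gives 2-hydroxy-4,5-dimethoxybenzoic acid F7. tert-Butyl 2,2,2-trichloroacetimidate gives tert-butyl 2-hydroxy-4,5-dimethoxybenzoate F8, the hydrogen-bonded phenol remaining free. PhI(OAc)2 in MeCN/H2O at 0 °C oxidises this para-methoxyphenol by ipso attack of water at C5 and loss of methanol and gives 8.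

## Further compounds

F1 | step 6 | 2-(bromomethyl)-7-[(tert-butyldimethylsilyl)oxy]-5-heptyl-4H-chromen-4-one | CCCCCCCc1cc(O[Si](C)(C)C(C)(C)C)cc2oc(CBr)cc(=O)c12
F2 | step 6 | [2-(tert-butoxycarbonyl)-3,5,6-trimethoxyphenyl]zinc chloride | COc1cc(OC)c(C(=O)OC(C)(C)C)c([Zn]Cl)c1OC
F3 | step 6 | tert-butyl 2-({7-[(tert-butyldimethylsilyl)oxy]-5-heptyl-4-oxo-4H-chromen-2-yl}methyl)-3,4,6-trimethoxybenzoate | CCCCCCCc1cc(O[Si](C)(C)C(C)(C)C)cc2oc(Cc3c(OC)c(OC)cc(OC)c3C(=O)OC(C)(C)C)cc(=O)c12
F4 | step 3 | 7-[(tert-butyldimethylsilyl)oxy]-5-heptyl-2-methyl-4H-chromen-4-one | CCCCCCCc1cc(O[Si](C)(C)C(C)(C)C)cc2oc(C)cc(=O)c12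
F5 | step 3 | tert-butyl 2-{7-[(tert-butyldimethylsilyl)oxy]-5-heptyl-4-oxo-4H-chromen-2-yl}acetate | CCCCCCCc1cc(O[Si](C)(C)C(C)(C)C)cc2oc(CC(=O)OC(C)(C)C)cc(=O)c12
F6 | step 3 | tert-butyl 2-(2-tert-butoxy-1-{7-[(tert-butyldimethylsilyl)oxy]-5-heptyl-4-oxo-4H-chromen-2-yl}-2-oxoethyl)-3,6-dihydroxy-4-methoxybenzoate (racemic) | CCCCCCCc1cc(O[Si](C)(C)C(C)(C)C)cc2oc(C(C(=O)OC(C)(C)C)c3c(O)c(OC)cc(O)c3C(=O)OC(C)(C)C)cc(=O)c12
F7 | step 5 | 2-hydroxy-4,5-dimethoxybenzoic acid | COc1cc(O)c(C(=O)O)cc1OC
F8 | step 5 | tert-butyl 2-hydroxy-4,5-dimethoxybenzoate | COc1cc(O)c(C(=O)OC(C)(C)C)cc1OC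
F9 | step 7 | 2,4,5-trihydroxybenzoic acid | Oc1cc(O)c(C(=O)O)cc1O
F10 | step 7 | benzyl 4-(benzyloxy)-2,5-dihydroxybenzoate | O=C(OCc1ccccc1)c1cc(O)c(OCc2ccccc2)cc1O
F11 | step 7 | benzyl 4-(benzyloxy)-3,6-dioxocyclohexa-1,4-diene-1-carboxylate | O=C(OCc1ccccc1)C1=CC(=O)C(OCc2ccccc2)=CC1=O
F12 | step 7 | benzyl 4-(benzyloxy)-2-[(5-heptyl-7-hydroxy-4-oxo-4H-chromen-2-yl)methyl]-3,6-dihydroxybenzoate | CCCCCCCc1cc(O)cc2oc(Cc3c(O)c(OCc4ccccc4)cc(O)c3C(=O)OCc5ccccc5)cc(=O)c12
A1 | alternative 1 | 2-[2-(methoxycarbonyl)-3,5,6-trimethoxyphenyl]acetic acid | COC(=O)c1c(OC)cc(OC)c(OC)c1CC(=O)O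
A2 | alternative 1 | methyl 2-[4-(2-heptyl-6-hydroxy-4-methoxyphenyl)-2,4-dioxobutyl]-3,4,6-trimethoxybenzoate | CCCCCCCc1cc(OC)cc(O)c1C(=O)CC(=O)Cc1c(OC)c(OC)cc(OC)c1C(=O)OC
A3 | alternative 2 | 3,5,6-trimethoxy-2-(trimethylsilyl)phenyl trifluoromethanesulfonate | COc1cc(OC)c(OC)c(OS(=O)(=O)C(F)(F)F)c1[Si](C)(C)C
A4 | alternative 2 | 3,4,6-trimethoxybenzyne | COC1=CC(OC)=C(OC)C#C1
A5 | alternative 2 | methyl 3,4,6-trimethoxy-2-(2-methoxy-2-oxoethyl)benzoate | COC(=O)Cc1c(OC)c(OC)cc(OC)c1C(=O)OC
A6 | alternative 3 | tert-butyl[(4-methoxyfuran-2-yl)oxy]dimethylsilane | COc1coc(O[Si](C)(C)C(C)(C)C)c1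
A7 | alternative 3 | methyl 6-[(tert-butyldimethylsilyl)oxy]-3-hydroxy-4-methoxy-2-(2-methoxy-2-oxoethyl)benzoate | COC(=O)Cc1c(O)c(OC)cc(O[Si](C)(C)C(C)(C)C)c1C(=O)OC
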